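**Retrosynthetic overview**
- The target comes from its 3′,4′-di-O-benzyl ether by neutral hydrogenolysis; acid is avoided once the tertiary alcohol is free.
- Ring A is cut at C7–C8 and C5–C6: a 6-aryl-2-methyl-4-pyranone-3-carboxylate (rings B and C in place; ester carbon = C5, methyl = C8) plus a trans-fused bicyclic δ-lactone (carbonyl = C7, α-carbon = C6, β-carbon = benzylic CH2). The lactone is the acyl donor and its ring oxygen is released as the tertiary alcohol.
- The δ-lactone comes from (E)-5,9-dimethyldeca-4,8-dienoic acid by enantioselective proton-initiated bicyclisation (cyclohexane and lactone rings together, both stereocentres set), and the acid from geranyl bromide and acetic acid.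
- The pyranone comes from an aroylketene (from the acyl Meldrum's acid of 3,4-bis(benzyloxy)benzoic acid) and ethyl 3-pyrrolidinocrotonate.
- Ring order: cyclohexane and lactone in one operation; ring C on the preformed ring B; ring A last, with opening of the lactone.

Assumption: the (R)-BINOL-derived LBA is taken to give the "normal" terpenoid enantiomeric series (here 4aS,8aS), by analogy with its reported use; if chiral HPLC of the lactone shows the opposite sense, the (S)-ligand is used with no other change.

**Step 1**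
Reactants: 1 geranyl bromide [(2E)-1-bromo-3,7-dimethylocta-2,6-diene]; 2 acetic acid
Product: 4 (4E)-5,9-dimethyldeca-4,8-dienoic acid, via dilithioacetate 3 (not isolated)
Conditions: 2, LDA (2.2 equiv, commercial solution), THF/DMPU, 0 → 40 °C; then 1, 0 °C → rt; 1 M HCl work-up
Reagents that add atoms: none
Why: Carboxylic acid dianion alkylation: the acetic acid dianion is C-alkylated by the primary allylic bromide (SN2), which keeps the (E)-alkene and gives the C12 dienoic acid directly; no stereocentre is formed.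

**Step 2**
Reactants: 4 (4E)-5,9-dimethyldeca-4,8-dienoic acid
Product: 5 (4aS,8aS)-5,5,8a-trimethyloctahydro-2H-chromen-2-one (trans-fused δ-lactone)
Conditions: (R)-2-benzyloxy-2′-hydroxy-1,1′-binaphthyl·SnCl4 (1.2 equiv, preformed; ligand recovered), toluene, −78 °C, 48–72 h
Reagents that add atoms: none
Why: Yamamoto–Ishihara LBA (Lewis acid-assisted chiral Brønsted acid) proton-initiated polyene cyclisation: enantioface-selective protonation of the terminal alkene, chair-like anti addition across the (E)-4,5-alkene and capture of the tertiary cation by the carboxyl oxygen form the cyclohexane and the δ-lactone in one operation and set both stereocentres (trans fusion from the E geometry, absolute sense from the (R)-ligand), by analogy with the γ-lactone series.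

**Step 3**
Reactants: 6 3,4-bis(benzyloxy)benzoic acid; 7 Meldrum's acid (2,2-dimethyl-1,3-dioxane-4,6-dione)
Product: 8 5-{[3,4-bis(benzyloxy)phenyl](hydroxy)methylidene}-2,2-dimethyl-1,3-dioxane-4,6-dione
Conditions: DCC (1.1 equiv), DMAP (1.5 equiv), CH2Cl2, 0 °C → rt
Reagents that add atoms: none
Why: Carbodiimide/DMAP C-acylation of Meldrum's acid (Oikawa–Yonemitsu type) gives the enolised acyl Meldrum's acid as a storable aroylketene precursor; no stereocentre is formed.

**Step 4**
Reactants: 8 acyl Meldrum's acid; 9 ethyl (2E)-3-(pyrrolidin-1-yl)but-2-enoate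
Product: 12 ethyl 6-[3,4-bis(benzyloxy)phenyl]-2-methyl-4-oxo-4H-pyran-3-carboxylate, via aroylketene 10 (not isolated), via C-acylated enamino ester 11 (not isolated)
Conditions: 9 (1.5 equiv), toluene, 90 °C, 2 h; then TsOH·H2O (1.5 equiv), 60 °C
Reagents that add atoms: none
Why: Acylketene γ-pyrone synthesis: thermal retro-[4+2] of 8 releases the aroylketene, which C-acylates the nucleophilic β-enamino ester, and acid then closes the pyranone by attack of the aryl-ketone enol oxygen on the enamine carbon with loss of pyrrolidine, so 2-methyl, 3-ester and 6-aryl are fixed by connectivity; no stereocentre is formed.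

**Step 5**
Reactants: 12 pyranone ester; 5 (4aS,8aS)-δ-lactone
Product: 15 2-[3,4-bis(benzyloxy)phenyl]-5,7-dihydroxy-6-{[(1S,2S)-2-hydroxy-2,6,6-trimethylcyclohexyl]methyl}-4H-chromen-4-one, via lithiated pyranone 13 (not isolated), via ring-opened keto ester 14 (not isolated)
Conditions: 12, LDA (1.1 equiv), THF/DMPU, −78 °C; 5, −78 → 0 °C; LDA (2.5 equiv), −78 → 25 °C; AcOH quench at 0 °C
Reagents that add atoms: none
Why: Proposed new method: the lateral (vinylogous) carbanion of the 2-methyl group acylates at the lactone carbonyl (Claisen; the tertiary alkoxide is the internal leaving group, so the tertiary alcohol appears with its C–O bond and configuration untouched), then the α′-carbanion of the new ketone formed with excess LDA closes onto the neighbouring ethyl ester (Dieckmann) and the cyclic triketone tautomerises irreversibly to the 5,7-dihydroxy A ring with the side chain fixed at C6; the closest known reaction types are the Staunton–Weinreb/toluate-anion naphthol annulations and the Harris biomimetic Claisen cyclisation of polyketo esters, and both stereocentres are carried through unchanged.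

**Step 6**
Reactants: 15 dibenzyl-protected flavone
Product: 16 2-(3,4-dihydroxyphenyl)-5,7-dihydroxy-6-{[(1S,2S)-2-hydroxy-2,6,6-trimethylcyclohexyl]methyl}-4H-chromen-4-one (target, CNP0257603.1)
Conditions: H2 (1 atm), 10% Pd/C, THF/MeOH, rt
Reagents that add atoms: none
Why: Heterogeneous hydrogenolysis of the two benzyl aryl ethers frees the catechol under neutral conditions, so the tertiary alcohol next to the C5/C7 phenols is not ionised (no closure to a hexahydroxanthene) and the flavone C2=C3 bond and both stereocentres are untouched.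

**Compound list**
1 | geranyl bromide, (2E)-1-bromo-3,7-dimethylocta-2,6-diene | CC(C)=CCC/C(C)=C/CBr | starting material
2 | acetic acid | CC(=O)O | starting material
3 | dilithioacetate (dilithium ethene-1,1-diolate; not isolated) | [Li+].[Li+].C=C([O-])[O-] | intermediate
4 | (4E)-5,9-dimethyldeca-4,8-dienoic acid | CC(C)=CCC/C(C)=C/CCC(=O)O | intermediate
5 | (4aS,8aS)-5,5,8a-trimethyloctahydro-2H-chromen-2-one | CC1(C)CCC[C@]2(C)OC(=O)CC[C@@H]12 | intermediate
6 | 3,4-bis(benzyloxy)benzoic acid | OC(=O)c1ccc(OCc2ccccc2)c(OCc2ccccc2)c1 | starting material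
7 | Meldrum's acid | CC1(C)OC(=O)CC(=O)O1 | starting material
8 | 5-{[3,4-bis(benzyloxy)phenyl](hydroxy)methylidene}-2,2-dimethyl-1,3-dioxane-4,6-dione | CC1(C)OC(=O)C(=C(O)c2ccc(OCc3ccccc3)c(OCc3ccccc3)c2)C(=O)O1 | intermediate
9 | ethyl (2E)-3-(pyrrolidin-1-yl)but-2-enoate | CCOC(=O)/C=C(\C)N1CCCC1 | starting material
10 | 3-[3,4-bis(benzyloxy)phenyl]-3-oxoprop-1-en-1-one (aroylketene; not isolated) | O=C=CC(=O)c1ccc(OCc2ccccc2)c(OCc2ccccc2)c1 | intermediate
11 | ethyl 2-{3-[3,4-bis(benzyloxy)phenyl]-3-oxopropanoyl}-3-(pyrrolidin-1-yl)but-2-enoate (not isolated) | CCOC(=O)C(C(=O)CC(=O)c1ccc(OCc2ccccc2)c(OCc2ccccc2)c1)=C(C)N1CCCC1 | intermediate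
12 | ethyl 6-[3,4-bis(benzyloxy)phenyl]-2-methyl-4-oxo-4H-pyran-3-carboxylate | CCOC(=O)c1c(C)oc(-c2ccc(OCc3ccccc3)c(OCc3ccccc3)c2)cc1=O | intermediate
13 | lateral lithium anion of 12 (2-lithiomethyl pyranone ester; not isolated) | [Li+].[CH2-]c1oc(-c2ccc(OCc3ccccc3)c(OCc3ccccc3)c2)cc(=O)c1C(=O)OCC | intermediate
14 | ethyl 6-[3,4-bis(benzyloxy)phenyl]-2-{4-[(1S,2S)-2-hydroxy-2,6,6-trimethylcyclohexyl]-2-oxobutyl}-4-oxo-4H-pyran-3-carboxylate (in the flask as its lithium alkoxide/enolate; not isolated) | CCOC(=O)c1c(CC(=O)CC[C@H]2C(C)(C)CCC[C@]2(C)O)oc(-c3ccc(OCc4ccccc4)c(OCc5ccccc5)c3)cc1=O | intermediate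
15 | 2-[3,4-bis(benzyloxy)phenyl]-5,7-dihydroxy-6-{[(1S,2S)-2-hydroxy-2,6,6-trimethylcyclohexyl]methyl}-4H-chromen-4-one | CC1(C)CCC[C@](C)(O)[C@H]1Cc1c(O)cc2oc(-c3ccc(OCc4ccccc4)c(OCc5ccccc5)c3)cc(=O)c2c1O | intermediate
16 | 2-(3,4-dihydroxyphenyl)-5,7-dihydroxy-6-{[(1S,2S)-2-hydroxy-2,6,6-trimethylcyclohexyl]methyl}-4H-chromen-4-one | CC1(C)CCC[C@](C)(O)[C@H]1Cc1c(O)cc2oc(-c3ccc(O)c(O)c3)cc(=O)c2c1O | target

**Totals**
Total step count: 6. Longest linear sequence: 4 steps (1 → 2 → 5 → 6, or 3 → 4 → 5 → 6).

**Three steps most likely to fail**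

Step 5 is the most likely to fail. The lateral anion of 12 is stabilised by both the ring ketone and the ester and may be too weak a nucleophile for the lactone, and O-acylation to an enol lactone may compete with the Dieckmann closure. The fallback sets out from 12 (with 5) and comes back at 15. Compound 12 is saponified (LiOH, THF/H2O, 0 °C) to 6-[3,4-bis(benzyloxy)phenyl]-2-methyl-4-oxo-4H-pyran-3-carboxylic acid F1. With 2.2 equiv LDA this gives the carboxylate/lateral dianion, a much stronger nucleophile of the o-toluic acid dianion type, which opens lactone 5 to 6-[3,4-bis(benzyloxy)phenyl]-2-{4-[(1S,2S)-2-hydroxy-2,6,6-trimethylcyclohexyl]-2-oxobutyl}-4-oxo-4H-pyran-3-carboxylic acid F2. The acid is activated with CDI to the acyl imidazolide F3, and DBU in THF at 50 °C closes ring A by C-acylation and aromatisation to 15; imidazole returns any O-acylated material to the acyl imidazolide.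

Step 2 is the second risk. The enantiomeric excess or yield of the LBA bicyclisation may be too low, because δ-lactone closure is slower than the γ case and monocyclic olefin acids may form; a modest ee could also be raised by recrystallising 15. The fallback sets out from 4 and comes back at 5. Racemic cyclisation (ClSO3H, 2-nitropropane, −78 °C) gives the racemic trans-5,5,8a-trimethyloctahydro-2H-chromen-2-one F4. Aminolysis with (S)-1-phenylethylamine/AlMe3 gives two diastereomeric hydroxy amides that are separated by crystallisation or chromatography: (S)-N-(1-phenylethyl)-3-[(1S,2S)-2-hydroxy-2,6,6-trimethylcyclohexyl]propanamide F5 is kept, and (S)-N-(1-phenylethyl)-3-[(1R,2R)-2-hydroxy-2,6,6-trimethylcyclohexyl]propanamide F6 is discarded. Relactonisation of the kept amide (aq. H2SO4/dioxane, 60 °C) gives 5 and returns the amine.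

Step 4 is the third risk. The aroylketene may be lost to dimerisation or to salt formation between 8 and 9, and the acid closure may give a 2-pyranone by attack on the ester. The fallback sets out from 6 and comes back at 12. Acid 6 is esterified (MeI, K2CO3, DMF) to methyl 3,4-bis(benzyloxy)benzoate F7. The dianion of commercial ethyl 2-acetyl-3-oxobutanoate (NaH, then LDA, THF) is acylated at its terminal methyl by this ester (β-diketone dianion Claisen) to give ethyl 2-acetyl-5-[3,4-bis(benzyloxy)phenyl]-3,5-dioxopentanoate F8. Cyclodehydration of the triketo ester (TFA, CH2Cl2, rt) gives 12.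

**Further compounds**
F1 | step 5 | 6-[3,4-bis(benzyloxy)phenyl]-2-methyl-4-oxo-4H-pyran-3-carboxylic acid | Cc1oc(-c2ccc(OCc3ccccc3)c(OCc3ccccc3)c2)cc(=O)c1C(=O)O
F2 | step 5 | 6-[3,4-bis(benzyloxy)phenyl]-2-{4-[(1S,2S)-2-hydroxy-2,6,6-trimethylcyclohexyl]-2-oxobutyl}-4-oxo-4H-pyran-3-carboxylic acid | OC(=O)c1c(CC(=O)CC[C@H]2C(C)(C)CCC[C@]2(C)O)oc(-c3ccc(OCc4ccccc4)c(OCc5ccccc5)c3)cc1=O
F3 | step 5 | 1-imidazolyl ketone (acyl imidazolide) of F2 | O=C(n1ccnc1)c1c(CC(=O)CC[C@H]2C(C)(C)CCC[C@]2(C)O)oc(-c3ccc(OCc4ccccc4)c(OCc5ccccc5)c3)cc1=O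
F4 | step 2 | racemic trans-5,5,8a-trimethyloctahydro-2H-chromen-2-one (1:1 mixture of enantiomers) | CC1(C)CCC[C@]2(C)OC(=O)CC[C@@H]12.CC1(C)CCC[C@@]2(C)OC(=O)CC[C@H]12
F5 | step 2 | (S)-N-(1-phenylethyl)-3-[(1S,2S)-2-hydroxy-2,6,6-trimethylcyclohexyl]propanamide | C[C@H](NC(=O)CC[C@H]1C(C)(C)CCC[C@]1(C)O)c1ccccc1
F6 | step 2 | (S)-N-(1-phenylethyl)-3-[(1R,2R)-2-hydroxy-2,6,6-trimethylcyclohexyl]propanamide | C[C@H](NC(=O)CC[C@@H]1C(C)(C)CCC[C@@]1(C)O)c1ccccc1
F7 | step 4 | methyl 3,4-bis(benzyloxy)benzoate | COC(=O)c1ccc(OCc2ccccc2)c(OCc2ccccc2)c1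
F8 | step 4 | ethyl 2-acetyl-5-[3,4-bis(benzyloxy)phenyl]-3,5-dioxopentanoate | CCOC(=O)C(C(C)=O)C(=O)CC(=O)c1ccc(OCc2ccccc2)c(OCc2ccccc2)c1
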